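Count target as the share of substrate that the enzyme converts before the background step takes it.

    substrate + enzyme → target + enzyme, rate k1*[substrate]*[enzyme]/(1 + ([substrate]/Km1) + ([target]/Kp1)) (Km1 = 2.0 mM, Kp1 = 34 mM, k1 = 1700 L mol⁻¹ s⁻¹)
    substrate → uncatalysed product (k2 = 1.7 × 10⁻⁴ s⁻¹)
    enzyme + target → spent catalyst (k3 = 0.0018 L mol⁻¹ s⁻¹)

| flask | substrate | enzyme | remark | time |
|---|---|---|---|---|
| eta | 40 mM | 4.0 µM | one stirred flow tank at steady state, fed with the mixture as stated, mean residence time 12 h |  |
| gamma | 40 mM | 4.0 µM | everything together in a closed stirred flask, run for 12 h | 12 h |
| epsilon | 40 mM (fed, over 12.0 h) | 4.0 µM | a stirred flask in which substrate is dosed at a steady rate over 12.0 h without added volume, worked up at 12 h | 12 h |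

- the stated concentrations are those of everything mixed, before any reaction; amounts are the same in each set-up
- the feed brings no volume worth counting
- run time (gamma): 12 h

* the set-up with the highest amount of target at the outlet or at the end, in percent of the substrate put in ("none" if the first two lie within 2 percentage points) (eta / gamma / epsilon / none)
* amount of target at the outlet or at the end, in percent of the substrate put in, eta
* amount of target at the outlet or at the end, in percent of the substrate put in, gamma
* amount of target at the outlet or at the end, in percent of the substrate put in, epsilon

Carry the enzyme ratio, the rate constant of the first step times the enzyme charged over the rate constant of the second step: 40.0. Multiply it by the fraction of enzyme still working and divide by one plus substrate over Km plus target over Kp: this is the selectivity factor at that moment, target made per uncatalysed product.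

Turn the vessel first. For gamma, keep the enzyme whole, leave out inhibition by target, and integrate the share from the charge down to nothing. The yield is the ratio times Km over the charge, times the natural logarithm of (ratio plus one plus charge over Km) over (ratio plus one): 79.5 %.

For eta, drop the substrate term and set target at the whole charge. The enzyme balance then leaves a working fraction of 24.3 %, so the factor is 4.47 and the yield 81.7 %.

For epsilon, let target climb steadily with the dose and read the factor at mid-dose as the average. Target at mid-dose is half the charge, and up to that moment, over half the dosing time, it averages half of that level, so the working fraction at mid-dose is 67.8 %, the factor is 17.1 and the yield 94.5 %. This ranks epsilon highest.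

The forecast names epsilon, with 80.5 % for eta, 78 % for gamma and 89 % for epsilon, on the ground that “the dosed flask still keeps the best selectivity until late”. My figure for epsilon stands higher than the forecast's.

The simulation gives 80.6 % for eta, 78.4 % for gamma and 89.8 % for epsilon, so epsilon leads.

Turn the enzyme next, in gamma's flask with 0.016 mM of enzyme. The ratio becomes 160, and the same logarithm gives 93.7 %. That flask ends with 93.3 % target and 6.67 % uncatalysed product.

The rate constants belong to no real substance, and the outcome is calculated.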